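**The split.** The ratio I watch in this flask is target over what is lost by a route other than target at 25.0 h: I call it the split S, a selectivity factor. To get it, I subtract intermediate, target and the impurity's share from the charge. I assume that impurity takes starting material one for one, and I neglect whatever starting material remains. The ash run reads S = 1.50. If the target route is first order in c_intermediate and the lost route second order, then c_intermediate sets the order and S should follow c_partner/c_starting material. The split constant K, S times c_starting material over c_partner, is 1.43 from ash.

| flask | starting material | partner | protic impurity | remark | time |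
|---|---|---|---|---|---|
| ash | 0.10 M | 0.105 M | 5 mM | run made earlier |  |
| oak | 0.050 M | 0.105 M | 5 mM | run made earlier |  |
| larch | 0.20 M | 0.105 M | 5 mM | run made earlier |  |
| maple | 0.10 M | 0.105 M | 10 mM | run made earlier |  |
| beta | 0.10 M | 0.105 M | 5.00 mM | one stirred flow tank at steady state, fed with the mixture as stated, mean residence time 75.0 h |  |
| zeta | 0.10 M | 0.105 M | 5.00 mM | everything together in a closed stirred flask, run for 25 h | 25 h |
| epsilon | 0.10 M | 0.105 M | 5.00 mM | a single well-mixed tank run continuously and read at steady state, 25 h in it on average |  |
| eta | 0.10 M | 0.105 M | 5.00 mM | a tube with plug flow, the mixed feed as stated, residence time 25 h | 25 h |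

| run | time / h | intermediate / % | target / % |
|---|---|---|---|
| ash | 2.00 | 34.8 | 4.5 |
| ash | 3.00 | 41.1 | 8.9 |
| ash | 6.00 | 41.4 | 21.1 |
| ash | 10.0 | 30.2 | 34.2 |
| ash | 15.0 | 19.2 | 42.4 |
| ash | 25.0 | 9.0 | 51.6 |
| oak | 2.00 | 34.9 | 4.5 |
| oak | 3.00 | 41.0 | 9.1 |
| oak | 6.00 | 42.6 | 23.3 |
| oak | 10.0 | 32.4 | 38.5 |
| oak | 15.0 | 20.9 | 50.8 |
| oak | 25.0 | 8.8 | 63.0 |
| larch | 4.00 | 39.1 | 12.8 |
| larch | 8.00 | 30.2 | 22.9 |
| larch | 12.0 | 21.0 | 28.6 |
| larch | 15.0 | 16.2 | 31.6 |
| larch | 20.0 | 11.0 | 35.0 |
| larch | 25.0 | 8.1 | 35.8 |
| maple | 2.00 | 33.6 | 4.7 |
| maple | 6.00 | 38.7 | 21.0 |
| maple | 12.0 | 24.3 | 36.5 |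
| maple | 20.0 | 12.2 | 46.8 |
| maple | 25.0 | 8.4 | 49.4 |

(readings scatter by 0.3 percentage points)

- the stated concentrations are those of everything mixed, before any reaction; amounts are the same in each set-up
- the earlier runs were made in a closed, stirred flask

1. the set-up with the highest amount of intermediate at the outlet or at the end, in percent of the starting material put in ("none" if the first two lie within 2 percentage points) (beta / zeta / epsilon / eta / none)
2. amount of intermediate at the outlet or at the end, in percent of the starting material put in, beta
3. amount of intermediate at the outlet or at the end, in percent of the starting material put in, zeta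
4. amount of intermediate at the outlet or at the end, in percent of the starting material put in, epsilon
5. amount of intermediate at the outlet or at the end, in percent of the starting material put in, eta

**Starting material.** By hand, K gives S = 3.00 for oak, and oak reads 3.46. For larch, K gives 0.750 and larch reads 0.668. The direction holds, while intermediate at 25.0 h reads 8.8% in oak and 8.1% in larch.

**Protic impurity.** By hand, doubling it leaves S unchanged. The maple run reads 1.53, with intermediate at 8.4%.

**Vessel and time.** Zeta and eta repeat the ash mixture and time, so I commit to 9.0% for both. In ash, intermediate falls from 41.4% at 6.00 h to that reading. A tank keeps receiving fresh feed, so I expect both tanks above it, with epsilon above beta. I reckon no tank number of my own.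

**The forecast.** It gives beta 11.4%, zeta 9%, epsilon 20%, eta 9%, best epsilon, and says “Zeta and eta have the same history as ash”.

**The result.** Zeta and eta give 8.65%, epsilon 21.6%, beta 12.8%, so the best is epsilon, as forecast. The forecast's 9% for eta would be wrong if that amount moved: it moves by 5 points at the nearest times 19.2 h and 37.8 h with the amounts held, or at the nearest partner charges 0.0592 M and 0.176 M with the time and the other amounts held.

    starting material → intermediate (k = 7.90 × 10⁻⁵ /s)
    partner + intermediate → target (k = 3.10 × 10⁻⁴ /M/s)
    2 intermediate → homo product (k = 2.70 × 10⁻⁴ /M/s)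
    starting material + protic impurity → quenched substrate (k = 0.00880 /M/s)

**Less partner.** K gives S = 1.50 for eta, the ash reading again since the charges match, and eta's target 51.5% over homo product 34.8% is 1.48. The neighbour charged with 0.063 M of partner reckons to 0.900. It gives target 34.8% and homo product 46.9%, a split of 0.742, with intermediate at 13.2%.

The readings are calculated for substances that don't exist, and the scatter is random.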